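The 2,3-dihydrobenzofuran is cut at C3–C3a and traced back to a flavanone. O1, the 2S carbon with its 4-oxygenated aryl group, the C4 oxygen and C6 of the target are O1, C2, O5 and C7 of (S)-naringenin, whose six-membered heterocycle must lose one carbon. Trivalent iodine in acidic trimethyl orthoformate shifts ring A carbon C4a from the carbonyl carbon to C3. This one operation forms C3–C3a, contracts the ring, places the C3 substituent trans to the untouched C2 centre, and expels C4 as a methyl ester handle. The precursor is the (2S)-flavanone bearing 5-OMe, a 7-(6-methoxybenzofuran-2-yl) group and a ring-B-deactivating 4'-tosylate.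

Key step: step 5

Assumption: (S)-naringenin is bought as the enantiopure 2S form, since material sold simply as "naringenin" is often racemic. Its ee is checked by chiral HPLC on receipt and again at the precursor and carboxylic acid stages.

Design remarks
- The target is the trans-(2S,3S) isomer. C2 of naringenin maps onto C2 of the target with the same spatial arrangement and the same descriptor.
- O4' carries a tosylate rather than an alkyl ether. A p-alkoxyphenyl group at C2 is itself an excellent migrating group (the isoflavone pathway) and makes C2–O1 acid-labile.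
- The sulfonate suppresses both problems. It is inert to Pd/PCy3 at room temperature, to LiOH at or below 40 °C and to BBr3, and it also shields C2–O1 during the demethylation.
- The resorcinol ring is not built on the ester carbon by acylating a β-diketone dianion. The C3–H (benzylic and α to the ester) would be deprotonated first, and 1,3,5-triketones prefer γ-pyrone closure or need hot alkali to aromatise.
- The 3,5-dioxygenated ring is therefore attached by decarboxylative arylation. As a consequence, C3 is created in step 5, planarised in step 8 and fixed there again, trans, by the C2 aryl group. C2 is never broken.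
- No step before the contraction uses a base able to enolise the flavanone.

Step 1
Reactants: 1 (S)-naringenin
Product: 2 (2S)-5-hydroxy-2-(4-hydroxyphenyl)-4-oxochroman-7-yl trifluoromethanesulfonate
Conditions: PhNTf2 (1.0 equiv), Et3N (1.05 equiv), THF, 0 °C → rt
Reagents that add atoms: N-phenylbis(trifluoromethanesulfonimide), O=S(=O)(C(F)(F)F)N(c1ccccc1)S(=O)(=O)C(F)(F)F
Why: Chemoselective phenol triflation: one equivalent of amine ionises only the 7-OH (the most acidic phenol, para to the acyl carbon), the 4'-OH stays neutral, the 5-OH is held in its hydrogen bond to the ketone, and the 7-phenoxide lowers C3–H acidity so that C2 is not at risk.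

Step 2
Reactants: 2 (2S)-5-hydroxy-2-(4-hydroxyphenyl)-4-oxochroman-7-yl trifluoromethanesulfonate
Product: 3 4-[(2S)-5-hydroxy-4-oxo-7-(trifluoromethylsulfonyloxy)chroman-2-yl]phenyl 4-methylbenzenesulfonate
Conditions: TsCl (1.1 equiv), pyridine, CH2Cl2, 0 °C → rt
Reagents that add atoms: 4-toluenesulfonyl chloride, Cc1ccc(cc1)S(=O)(=O)Cl
Why: Standard phenol tosylation: the free 4'-OH reacts while the chelated 5-OH does not, and pyridine is far too weak a base to enolise the ketone and open the pyranone.

Step 3
Reactants: 3 4-[(2S)-5-hydroxy-4-oxo-7-(trifluoromethylsulfonyloxy)chroman-2-yl]phenyl 4-methylbenzenesulfonate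
Product: 4 4-[(2S)-5-methoxy-4-oxo-7-(trifluoromethylsulfonyloxy)chroman-2-yl]phenyl 4-methylbenzenesulfonate
Conditions: MeOH (3 equiv), PPh3 (1.8 equiv), DIAD (1.8 equiv), THF, 0 °C → rt
Reagents that add atoms: methanol, CO
Why: Mitsunobu etherification: the PPh3/DIAD betaine deprotonates the 5-OH (acidified by the meta triflate) and the phenoxide attacks the methyl group of MeO–PPh3+, an essentially neutral O-methylation that leaves C3–H and hence C2 alone.

Step 4
Reactants: 4 4-[(2S)-5-methoxy-4-oxo-7-(trifluoromethylsulfonyloxy)chroman-2-yl]phenyl 4-methylbenzenesulfonate; 5 (6-methoxybenzofuran-2-yl)boronic acid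
Product: 6 4-[(2S)-5-methoxy-7-(6-methoxybenzofuran-2-yl)-4-oxochroman-2-yl]phenyl 4-methylbenzenesulfonate
Conditions: 5 (1.5 equiv), Pd(OAc)2 (3 mol%), PCy3 (6 mol%), powdered KF (3.3 equiv), THF, rt
Reagents that add atoms: none
Why: Suzuki–Miyaura coupling: the triflate para to the ketone adds to zerovalent palladium at room temperature whereas the aryl tosylate does not, and sparingly soluble KF activates the boronic acid without making the medium basic enough for enolisation and chalcone opening.

Step 5
Reactants: 6 4-[(2S)-5-methoxy-7-(6-methoxybenzofuran-2-yl)-4-oxochroman-2-yl]phenyl 4-methylbenzenesulfonate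
Product: 10 methyl (2S,3S)-4-methoxy-6-(6-methoxybenzofuran-2-yl)-2-[4-(tosyloxy)phenyl]-2,3-dihydrobenzofuran-3-carboxylate, via methyl enol ether 7 (not isolated), via trans iodane ketal 8 (not isolated), via dimethoxycarbenium ion 9 (not isolated)
Conditions: conc. H2SO4 (0.5 equiv), HC(OMe)3/CH2Cl2, rt, 30 min; then PhI(OAc)2 (1.1 equiv, in portions), 0 °C → rt, dark; aq. NaHCO3
Reagents that add atoms: trimethyl orthoformate, COC(OC)OC; (diacetoxyiodo)benzene, CC(=O)OI(OC(C)=O)c1ccccc1 (its atoms are held only in 8)
Why: Acidic orthoformate turns ketone 6 into enol ether 7, and PhI(OAc)2 adds to C3 from the face opposite the pseudo-equatorial C2 aryl group while methanol caps C4, giving the trans-diequatorial iodane ketal 8. In 8 the equatorial C3–I bond is antiperiplanar to C4–C4a, so C4a slides from C4 to C3 through a phenonium-like bridged transition state as PhI departs, and the dimethoxycarbenium ion 9 loses a methyl group to acetate to give ester 10. This is the known oxidative 1,2-aryl migration of aryl ketones with trivalent iodine or Tl(NO3)3 in trimethyl orthoformate, in its established flavanone version that gives trans-2-aryl-2,3-dihydrobenzofuran-3-carboxylates. The five-membered ring is closed by a carbon-to-carbon aryl shift (ring contraction forming C3–C3a) and not by C–O bond formation, so O1–C2 and the 2S centre are never broken. The new C3 centre (3S) is controlled by C2, because anti addition of the iodane followed by inversion at C3 places the ester trans to the aryl group, which is also the thermodynamic epimer. The step needs C4a to out-migrate ring B and the C2 hydrogen and needs the oxidant to choose the enol ether over benzofuran C3: O1 and 5-OMe ortho and the benzofuranyl group para to C4a raise its migratory aptitude, the 4'-tosylate lowers that of ring B and blocks acid ionisation of C2–O1, and pre-forming 7 with only 1.1 equiv of oxidant spares the benzofuran.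

Step 6
Reactants: 10 methyl (2S,3S)-4-methoxy-6-(6-methoxybenzofuran-2-yl)-2-[4-(tosyloxy)phenyl]-2,3-dihydrobenzofuran-3-carboxylate
Product: 11 (2S,3S)-4-methoxy-6-(6-methoxybenzofuran-2-yl)-2-[4-(tosyloxy)phenyl]-2,3-dihydrobenzofuran-3-carboxylic acid
Conditions: LiOH·H2O (5 equiv), THF/H2O, rt → 40 °C; then 1 M HCl
Reagents that add atoms: lithium hydroxide, [Li+].[OH-]
Why: Saponification by acyl–oxygen cleavage: the methyl ester falls well below the temperature at which an aryl tosylate is attacked, ring opening by β-elimination of O1 would be the reverse of a disfavoured 5-endo-trig closure, and any C3 epimerisation is harmless because trans is the stable epimer.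

Step 7
Reactants: 12 1-bromo-3,5-dimethoxybenzene
Product: 14 (3,5-dimethoxyphenyl)zinc chloride as a titrated THF solution, via aryl Grignard reagent 13 (not isolated)
Conditions: Mg turnings, LiCl, THF, rt; then ZnCl2 (1.0 M in THF), 0 °C → rt
Reagents that add atoms: zinc chloride, Cl[Zn]Cl; magnesium, [Mg] (held only in 13)
Why: LiCl-assisted Grignard formation followed by transmetalation to zinc gives a mild aryl nucleophile that tolerates an activated ester and an aryl sulfonate.

Step 8
Reactants: 11 (2S,3S)-4-methoxy-6-(6-methoxybenzofuran-2-yl)-2-[4-(tosyloxy)phenyl]-2,3-dihydrobenzofuran-3-carboxylic acid; 14 (3,5-dimethoxyphenyl)zinc chloride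
Product: 17 4-[(2S,3S)-3-(3,5-dimethoxyphenyl)-4-methoxy-6-(6-methoxybenzofuran-2-yl)-2,3-dihydrobenzofuran-2-yl]phenyl 4-methylbenzenesulfonate, via NHPI ester 15 (not isolated), via C3 benzylic radical 16 (not isolated)
Conditions: N-hydroxyphthalimide (1.05 equiv), DIC (1.05 equiv), DMAP (5 mol%), CH2Cl2, rt; concentrate; then NiCl2·glyme (20 mol%), dtbbpy (40 mol%), 14 (3 equiv), THF/DMF, rt; chromatography to remove any cis isomer
Reagents that add atoms: N-hydroxyphthalimide, O=C1c2ccccc2C(=O)N1O (its atoms are held only in 15)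
Why: Carbodiimide esterification followed by nickel-catalysed decarboxylative Negishi arylation of the redox-active ester: monovalent nickel reduces 15, CO2 and phthalimide anion leave, the planar radical 16 (whose C2–O1 bond lies in the nodal plane, so β-scission does not compete) is captured by the aryl–nickel species on the face away from the C2 aryl group, and reductive elimination fixes the trans (3S) configuration of the target.

Step 9
Reactants: 17 4-[(2S,3S)-3-(3,5-dimethoxyphenyl)-4-methoxy-6-(6-methoxybenzofuran-2-yl)-2,3-dihydrobenzofuran-2-yl]phenyl 4-methylbenzenesulfonate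
Product: 18 4-[(2S,3S)-3-(3,5-dihydroxyphenyl)-4-hydroxy-6-(6-hydroxybenzofuran-2-yl)-2,3-dihydrobenzofuran-2-yl]phenyl 4-methylbenzenesulfonate
Conditions: BBr3 (10 equiv), CH2Cl2, −78 °C → rt; ice/MeOH quench
Reagents that add atoms: none
Why: Lewis-acid cleavage of aryl methyl ethers with BBr3, routine for 2-arylbenzofuran and resorcinol ethers: the sulfonate is inert and keeps ring B electron-poor, so the benzylic C2–O1 bond is not ionised and neither stereocentre moves.

Step 10
Reactants: 18 4-[(2S,3S)-3-(3,5-dihydroxyphenyl)-4-hydroxy-6-(6-hydroxybenzofuran-2-yl)-2,3-dihydrobenzofuran-2-yl]phenyl 4-methylbenzenesulfonate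
Product: 19 (2S,3S)-3-(3,5-dihydroxyphenyl)-6-(6-hydroxybenzofuran-2-yl)-2-(4-hydroxyphenyl)-2,3-dihydrobenzofuran-4-ol (CNP0112262.1)
Conditions: KOH (2 M aq., excess), MeOH, degassed, argon, 60 °C; then 1 M HCl
Reagents that add atoms: none
Why: Alkaline S–O cleavage of an aryl sulfonate: hydroxide attacks sulfur so the ring B C–O bond stays intact, C3–H is not acidic, and the phenoxide on ring A makes O1 a poor leaving group, so quinone-methide opening at C2 should not set in at 60 °C.

Compound list
1 | (S)-naringenin, (2S)-5,7-dihydroxy-2-(4-hydroxyphenyl)chroman-4-one | O=C1C[C@@H](c2ccc(O)cc2)Oc2cc(O)cc(O)c12 | starting material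
2 | (2S)-5-hydroxy-2-(4-hydroxyphenyl)-4-oxochroman-7-yl trifluoromethanesulfonate | O=C1C[C@@H](c2ccc(O)cc2)Oc2cc(OS(=O)(=O)C(F)(F)F)cc(O)c12 | intermediate
3 | 4-[(2S)-5-hydroxy-4-oxo-7-(trifluoromethylsulfonyloxy)chroman-2-yl]phenyl 4-methylbenzenesulfonate | O=C1C[C@@H](c2ccc(OS(=O)(=O)c3ccc(C)cc3)cc2)Oc2cc(OS(=O)(=O)C(F)(F)F)cc(O)c12 | intermediate
4 | 4-[(2S)-5-methoxy-4-oxo-7-(trifluoromethylsulfonyloxy)chroman-2-yl]phenyl 4-methylbenzenesulfonate | O=C1C[C@@H](c2ccc(OS(=O)(=O)c3ccc(C)cc3)cc2)Oc2cc(OS(=O)(=O)C(F)(F)F)cc(OC)c12 | intermediate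
5 | (6-methoxybenzofuran-2-yl)boronic acid | COc1ccc2cc(B(O)O)oc2c1 | starting material
6 | 4-[(2S)-5-methoxy-7-(6-methoxybenzofuran-2-yl)-4-oxochroman-2-yl]phenyl 4-methylbenzenesulfonate (key-step precursor) | O=C1C[C@@H](c2ccc(OS(=O)(=O)c3ccc(C)cc3)cc2)Oc2cc(-c3cc4ccc(OC)cc4o3)cc(OC)c12 | intermediate
7 | methyl enol ether of 6, 4-[(2S)-4,5-dimethoxy-7-(6-methoxybenzofuran-2-yl)-2H-chromen-2-yl]phenyl 4-methylbenzenesulfonate | COC1=C[C@@H](c2ccc(OS(=O)(=O)c3ccc(C)cc3)cc2)Oc2cc(-c3cc4ccc(OC)cc4o3)cc(OC)c12 | intermediate
8 | 4,4-dimethyl ketal of 6 bearing acetoxy(phenyl)iodanyl at C3, trans to the C2 aryl group (2R,3R by CIP only because iodine raises the rank of C3; C2 spatially unchanged) | COC1(OC)[C@H](I(OC(C)=O)c2ccccc2)[C@@H](c2ccc(OS(=O)(=O)c3ccc(C)cc3)cc2)Oc2cc(-c3cc4ccc(OC)cc4o3)cc(OC)c12 | intermediate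
9 | ring-contracted trans-(2S,3S) dihydrobenzofuran with a dimethoxycarbenium group on C3 | Cc1ccc(cc1)S(=O)(=O)Oc1ccc([C@H]2Oc3cc(-c4cc5ccc(OC)cc5o4)cc(OC)c3[C@@H]2C(OC)=[O+]C)cc1 | intermediate
10 | methyl (2S,3S)-4-methoxy-6-(6-methoxybenzofuran-2-yl)-2-[4-(tosyloxy)phenyl]-2,3-dihydrobenzofuran-3-carboxylate (key-step product) | Cc1ccc(cc1)S(=O)(=O)Oc1ccc([C@H]2Oc3cc(-c4cc5ccc(OC)cc5o4)cc(OC)c3[C@@H]2C(=O)OC)cc1 | intermediate
11 | (2S,3S)-4-methoxy-6-(6-methoxybenzofuran-2-yl)-2-[4-(tosyloxy)phenyl]-2,3-dihydrobenzofuran-3-carboxylic acid | Cc1ccc(cc1)S(=O)(=O)Oc1ccc([C@H]2Oc3cc(-c4cc5ccc(OC)cc5o4)cc(OC)c3[C@@H]2C(=O)O)cc1 | intermediate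
12 | 1-bromo-3,5-dimethoxybenzene | COc1cc(Br)cc(OC)c1 | starting material
13 | (3,5-dimethoxyphenyl)magnesium bromide | COc1cc([Mg]Br)cc(OC)c1 | intermediate
14 | (3,5-dimethoxyphenyl)zinc chloride | COc1cc([Zn]Cl)cc(OC)c1 | intermediate
15 | 1,3-dioxoisoindolin-2-yl (2S,3S)-4-methoxy-6-(6-methoxybenzofuran-2-yl)-2-[4-(tosyloxy)phenyl]-2,3-dihydrobenzofuran-3-carboxylate | Cc1ccc(cc1)S(=O)(=O)Oc1ccc([C@H]2Oc3cc(-c4cc5ccc(OC)cc5o4)cc(OC)c3[C@@H]2C(=O)ON2C(=O)c3ccccc3C2=O)cc1 | intermediate
16 | (2S)-configured C3 benzylic radical formed from 15 by loss of CO2 | Cc1ccc(cc1)S(=O)(=O)Oc1ccc([C@H]2Oc3cc(-c4cc5ccc(OC)cc5o4)cc(OC)c3[CH]2)cc1 | intermediate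
17 | 4-[(2S,3S)-3-(3,5-dimethoxyphenyl)-4-methoxy-6-(6-methoxybenzofuran-2-yl)-2,3-dihydrobenzofuran-2-yl]phenyl 4-methylbenzenesulfonate | Cc1ccc(cc1)S(=O)(=O)Oc1ccc([C@H]2Oc3cc(-c4cc5ccc(OC)cc5o4)cc(OC)c3[C@@H]2c2cc(OC)cc(OC)c2)cc1 | intermediate
18 | 4-[(2S,3S)-3-(3,5-dihydroxyphenyl)-4-hydroxy-6-(6-hydroxybenzofuran-2-yl)-2,3-dihydrobenzofuran-2-yl]phenyl 4-methylbenzenesulfonate | Cc1ccc(cc1)S(=O)(=O)Oc1ccc([C@H]2Oc3cc(-c4cc5ccc(O)cc5o4)cc(O)c3[C@@H]2c2cc(O)cc(O)c2)cc1 | intermediate
19 | (2S,3S)-3-(3,5-dihydroxyphenyl)-6-(6-hydroxybenzofuran-2-yl)-2-(4-hydroxyphenyl)-2,3-dihydrobenzofuran-4-ol | Oc1ccc([C@H]2Oc3cc(-c4cc5ccc(O)cc5o4)cc(O)c3[C@@H]2c2cc(O)cc(O)c2)cc1 | target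

Total step count: 10. Longest linear sequence: 9 (steps 1–6 and 8–10; step 7 is a one-step side branch).

Steps most likely to fail

Step 5. Several processes could outrun the wanted shift:
- migration of ring B or loss of the C2 hydrogen from the iodane adduct
- simple methanol substitution at C3
- attack of the oxidant on the electron-rich benzofuran C3

The fallback sets out from 6 and returns at 10. It forms the same C3–C3a bond without any electrophilic oxidant, by a Wolff ring contraction. Compound 6 is deprotonated with LiHMDS in THF at −78 °C and acylated with CF3CO2CH2CF3 to the 3-trifluoroacetyl flavanone F1. Detrifluoroacetylative diazo transfer (MsN3, Et3N, H2O, MeCN, rt) gives the 3-diazoflavanone F2. Irradiation at 365 nm in MeOH/THF lets C4a migrate to the carbene carbon, giving the ring-contracted ketene F3. Methanol adds to F3, and catalytic DBU in CH2Cl2 equilibrates the ester to trans 10. The cost is a short-lived cold enolate, so the ee is checked again at 10.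

Step 8. Capture of the stabilised C3 radical by nickel may be slow. That would open the way to radical dimerisation, hydrogen abstraction, β-hydride loss with aromatisation of the dihydrofuran, or insufficient facial selectivity. The fallback sets out from acid 11 and bromide 12 and returns at 17. It is a dual photoredox/nickel decarboxylative arylation ([Ir{dF(CF3)ppy}2(dtbbpy)]PF6, NiCl2·glyme, dtbbpy, Cs2CO3, DMF, blue LED, rt). Here the carboxylate itself is oxidised, the aryl partner is an electrophile that enters by oxidative addition, and the radical flux is throttled by the light intensity. Neither an activated ester nor an organozinc reagent is involved, and no new compound is made (F0).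

Step 4. Two processes threaten this step: erosion of the C2 configuration through fluoride-induced enolisation and reversible opening to the chalcone, and protodeboronation of the 2-benzofuranylboronic acid before transmetalation. The fallback sets out from 4 and returns at 6, and is a base-free Negishi coupling. Purchased 6-methoxybenzofuran F4 is deprotonated at C2 (n-BuLi, THF, −78 °C) to 2-lithio-6-methoxybenzofuran F5. This is transmetalated with ZnCl2 to (6-methoxybenzofuran-2-yl)zinc chloride F6. F6 is coupled with 4 under Pd(PPh3)4 in THF at rt to 40 °C. The organozinc halide neither enolises nor adds to the ketone.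

Further compounds
F1 | step 5 | 3-trifluoroacetyl derivative of 6 (C2 as in 6; C3 epimers and enol) | O=C1C(C(=O)C(F)(F)F)[C@@H](c2ccc(OS(=O)(=O)c3ccc(C)cc3)cc2)Oc2cc(-c3cc4ccc(OC)cc4o3)cc(OC)c12
F2 | step 5 | 3-diazo derivative of 6 (C2 as in 6) | O=C1C(=[N+]=[N-])[C@@H](c2ccc(OS(=O)(=O)c3ccc(C)cc3)cc2)Oc2cc(-c3cc4ccc(OC)cc4o3)cc(OC)c12
F3 | step 5 | ring-contracted ketene, 3-(oxomethylidene)-2,3-dihydrobenzofuran (C2 as in 6) | Cc1ccc(cc1)S(=O)(=O)Oc1ccc([C@H]2Oc3cc(-c4cc5ccc(OC)cc5o4)cc(OC)c3C2=C=O)cc1
F0 | step 8 | none | none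
F4 | step 4 | 6-methoxybenzofuran (purchased) | COc1ccc2ccoc2c1
F5 | step 4 | 2-lithio-6-methoxybenzofuran | COc1ccc2cc([Li])oc2c1
F6 | step 4 | (6-methoxybenzofuran-2-yl)zinc chloride | COc1ccc2cc([Zn]Cl)oc2c1
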